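The α-methylene-γ-butyrolactone is assembled from carbon dioxide, which supplies C12 and both lactone oxygens. In one flask a copper catalyst carboxylates the alkenyl boronate at C11 (germacrane numbering; new C11–C12 bond), and the carboxylate so formed displaces a mesylate at C8 with inversion (new O–C8 bond), closing the trans-disubstituted five-membered ring by 5-exo-tet attack. The step exploits the 1,3-relationship across C7 between the nucleophilic vinyl carbon C11 and the electrophilic carbinol carbon C8. The precursor is an acyclic syn-configured boryl mesylate obtained by asymmetric allylboration; the ten-membered carbocycle is closed afterwards by Nozaki–Hiyama–Kishi coupling between C5 and C6.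

Key step: step 13

Remark: locants C1–C15 follow germacrane numbering of the target (C1=C10, C4=C5, C6–OH, C7, C8–O, C11=C13, C12=O, C14 = methyl on C10, C15 = CH2O on C4).
Assumption: buta-2,3-dien-1-ol and 2-(tert-butyldiphenylsilyloxy)acetaldehyde are taken as purchasable; the facial preference of the phosphoric acid in step 11 is assigned by analogy with simple allylborations, and the other catalyst enantiomer would be used if the sense proves opposite.

Step 1
Reactants: 1 tert-butyl(but-3-yn-1-yloxy)dimethylsilane; 2 oxirane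
Product: 5 (E)-6-(tert-butyldimethylsilyloxy)-4-methylhex-3-en-1-ol, via alkenylalane 3 (not isolated), via lithium alanate 4 (not isolated)
Conditions: Me3Al, Cp2ZrCl2 (20 mol %), CH2Cl2, 0 °C → rt; evaporate; n-BuLi, THF–hexane, −78 → 0 °C; oxirane, 0 °C → rt; aq. Rochelle salt
Reagents that add atoms: trimethylaluminium, C[Al](C)C
Why: Negishi zirconium-catalysed syn-carboalumination puts CH3 on the internal and Al on the terminal alkyne carbon, which fixes the (E)-C1=C10 geometry, and the derived alanate opens oxirane with retention at the alkenyl carbon (C1–C2 bond).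

Step 2
Reactants: 5 (E)-6-(tert-butyldimethylsilyloxy)-4-methylhex-3-en-1-ol
Product: 6 (E)-(6-bromo-3-methylhex-3-en-1-yloxy)(tert-butyl)dimethylsilane
Conditions: CBr4, PPh3, 2,6-lutidine, CH2Cl2, 0 °C
Reagents that add atoms: carbon tetrabromide, BrC(Br)(Br)Br
Why: Appel bromination converts the primary alcohol into the bromide under neutral conditions that leave the TBS ether and the trisubstituted alkene untouched.

Step 3
Reactants: 6 (E)-(6-bromo-3-methylhex-3-en-1-yloxy)(tert-butyl)dimethylsilane; 7 prop-2-yn-1-ol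
Product: 10 (Z)-2-[(E)-6-(tert-butyldimethylsilyloxy)-4-methylhex-3-en-1-yl]-3-iodoprop-2-en-1-ol, via Grignard reagent 8 (not isolated), via alkenylmagnesium alkoxide 9 (not isolated)
Conditions: Mg, THF, 40 °C (gives 8); separately 7, EtMgBr (1.0 equiv), THF, 0 °C; then 8, CuI (10 mol %), Et2O–THF, rt; I2, THF, −40 → 0 °C
Reagents that add atoms: iodine, II
Why: Copper-catalysed anti-carbomagnesiation of the magnesium alkoxide of propargyl alcohol (Duboudin reaction) puts the alkyl group on the internal carbon (C4) and the alkoxide-chelated magnesium on the terminal carbon (C5), so iodinolysis with retention should give the (Z)-iodoalkene with iodine cis to the CH2OH group (C15).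

Step 4
Reactants: 11 2-(tert-butyldiphenylsilyloxy)acetaldehyde; 12 ethyl 2-(triphenyl-λ5-phosphanylidene)propanoate
Product: 13 ethyl (E)-4-(tert-butyldiphenylsilyloxy)-2-methylbut-2-enoate
Conditions: CH2Cl2, rt
Reagents that add atoms: none
Why: Wittig olefination with the stabilised α-methyl ylide should give the (E)-trisubstituted enoate of the side chain.

Step 5
Reactants: 13 ethyl (E)-4-(tert-butyldiphenylsilyloxy)-2-methylbut-2-enoate
Product: 14 (E)-4-(tert-butyldiphenylsilyloxy)-2-methylbut-2-enoic acid
Conditions: LiOH·H2O, THF–MeOH–H2O, rt; then aq. HCl to pH 3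
Reagents that add atoms: none
Why: Saponification of the ethyl ester with LiOH leaves the primary TBDPS ether and the alkene geometry intact.

Step 6
Reactants: 10 (Z)-2-[(E)-6-(tert-butyldimethylsilyloxy)-4-methylhex-3-en-1-yl]-3-iodoprop-2-en-1-ol; 14 (E)-4-(tert-butyldiphenylsilyloxy)-2-methylbut-2-enoic acid
Product: 15 C15 ester of 10 with acid 14
Conditions: DCC, DMAP (10 mol %), CH2Cl2, 0 °C → rt
Reagents that add atoms: none
Why: Steglich esterification acylates the only free hydroxyl (C15–OH), which installs the complete side chain before any stereocentre exists and needs no later hydroxyl differentiation.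

Step 7
Reactants: 15 C15 ester of 10 with acid 14
Product: 16 primary C8 alcohol (TBS ether of 15 removed)
Conditions: CSA (10 mol %), MeOH–CH2Cl2 (1:1), 0 °C
Reagents that add atoms: none
Why: Acid-catalysed methanolysis cleaves the primary TBS ether much faster than the TBDPS ether (selective desilylation), and both esters and the iodoalkene are inert at 0 °C.

Step 8
Reactants: 16 primary C8 alcohol
Product: 17 C8 aldehyde (β,γ-unsaturated)
Conditions: Dess–Martin periodinane, NaHCO3, CH2Cl2, 0 °C; used crude
Reagents that add atoms: none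
Why: Buffered Dess–Martin oxidation gives the β,γ-unsaturated aldehyde without acid or base that would move the C1=C10 double bond into conjugation.

Step 9
Reactants: 18 buta-2,3-dien-1-ol
Product: 19 1-[(buta-2,3-dien-1-yloxy)methyl]-4-methoxybenzene
Conditions: NaH, PMBCl, Bu4NI (cat.), THF, 0 °C → rt
Reagents that add atoms: 4-methoxybenzyl chloride, COc1ccc(CCl)cc1
Why: Williamson ether synthesis protects the future C6 oxygen as a PMB ether; the allene is stable to NaH at this temperature.

Step 10
Reactants: 19 1-[(buta-2,3-dien-1-yloxy)methyl]-4-methoxybenzene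
Product: 20 (Z)-2,3-bis(pinacolboryl)but-2-enyl 4-methoxybenzyl ether
Conditions: B2pin2, Pt(dba)2 (3 mol %), PCy3 (6 mol %), toluene, 50 °C
Reagents that add atoms: bis(pinacolato)diboron, CC1(C)OB(OC1(C)C)B1OC(C)(C)C(C)(C)O1
Why: Platinum(0)-catalysed diboration of the allene (Miyaura), steered to the terminal C=C by PCy3, adds both boron atoms syn from the face away from the CH2OPMB group, which should give the (Z)-allylboronate that already carries the alkenyl boronate of the future C11.

Step 11
Reactants: 17 C8 aldehyde; 20 (Z)-2,3-bis(pinacolboryl)but-2-enyl 4-methoxybenzyl ether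
Product: 22 (7S,8R)-homoallylic alcohol with C11 alkenyl boronate, via borate ester 21 (not isolated)
Conditions: (S)-TRIP phosphoric acid (10 mol %), 4 Å MS, toluene, −30 → 0 °C; aq. NaHCO3
Reagents that add atoms: none
Why: Chiral phosphoric acid-catalysed allylboration runs through a closed chair transition state in which the (Z)-γ-substituent is axial, which gives the syn relation of C7 and C8, while the catalyst selects the Si face of the aldehyde, so (7S,8R)-22 should form with the C11 boronate intact.

Step 12
Reactants: 22 (7S,8R)-homoallylic alcohol with C11 alkenyl boronate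
Product: 23 C8 mesylate of 22
Conditions: MsCl, Et3N, CH2Cl2, −20 → 0 °C
Reagents that add atoms: methanesulfonyl chloride, CS(=O)(=O)Cl
Why: Mesylation of the secondary C8 alcohol proceeds with retention and provides the leaving group for the lactonisation.

Step 13
Reactants: 23 C8 mesylate of 22; 24 carbon dioxide
Product: 27 (7S,8S)-trans-α-methylene-γ-butyrolactone (acyclic chain), via boronate complex 25 (not isolated), via potassium carboxylate 26 (not isolated)
Conditions: t-BuOK (1.05 equiv), THF, 0 °C; [(IPr)CuCl] (5 mol %), CO2 (1 atm), 65 °C; then DMF, 60 °C, same flask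
Reagents that add atoms: none
Why: t-BuOK first binds boron to give ate complex 25, which transmetalates the C11 alkenyl group to (IPr)Cu; insertion of CO2 into the Cu–C bond forms C11–C12, and carboxylate exchange releases potassium acrylate 26 while regenerating the catalyst. The closest known reaction types are the NHC–copper-catalysed carboxylation of alkenylboronic esters with CO2 and the O-alkylation of a carboxylate by a secondary sulfonate, here joined in one flask. Carboxylate 26 then closes the γ-lactone by intramolecular SN2 attack at C8 (5-exo-tet), which forms the O–C8 bond. No stereocentre is created at C11; C8 is inverted by backside attack (8R to 8S) and C7 is untouched, so the syn adduct is translated into the trans-disubstituted lactone. The step needs chemoselective activation of the C–B bond beside the iodoalkene and two esters, which the alkoxide-triggered transmetalation from boron provides, and substitution instead of E2 loss of the mesylate, which is favoured by pre-complexing the single equivalent of base to boron and by the five-membered closure that the 1,3-placement of C11 and C8 allows.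

Step 14
Reactants: 27 (7S,8S)-trans-α-methylene-γ-butyrolactone
Product: 28 primary C6 alcohol (PMB removed)
Conditions: DDQ, CH2Cl2–pH 7 buffer (10:1), 0 °C
Reagents that add atoms: none
Why: Oxidative PMB cleavage with DDQ under buffered conditions frees the primary C6 alcohol without touching the silyl ether, the iodoalkene or the α-methylene lactone, and the neutral medium should suppress translactonisation.

Step 15
Reactants: 28 primary C6 alcohol
Product: 29 C6 aldehyde
Conditions: Dess–Martin periodinane, NaHCO3, CH2Cl2, 0 °C; used crude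
Reagents that add atoms: none
Why: Buffered Dess–Martin oxidation gives the C6 aldehyde, which is used at once because C7–H is activated by the aldehyde and the neighbouring acrylate.

Step 16
Reactants: 29 C6 aldehyde
Product: 30 (6R,7S,8S)-germacranolide with TBDPS-protected side chain
Conditions: CrCl2 (10 equiv), NiCl2 (2 mol % of Cr), DMSO–THF, rt, 2 mM, slow addition
Reagents that add atoms: none
Why: In this Nozaki–Hiyama–Kishi macrocyclisation the alkenylchromium(III) species generated at C5 via nickel adds to the C6 aldehyde (10-exo-trig) with retention of the C4=C5 geometry, and a crown-like transition state with H6 anti to H7 and the chromium alkoxide on the ring periphery should give the (6R) alcohol.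

Step 17
Reactants: 30 (6R,7S,8S)-germacranolide with TBDPS-protected side chain
Product: 31 CNP0326626.1
Conditions: HF·pyridine, pyridine, THF, 0 °C → rt
Reagents that add atoms: none
Why: Buffered HF·pyridine cleaves the primary TBDPS ether of the side chain, and the allylic alcohol, both esters and the α-methylene lactone are stable to it.

Compound list
1 | tert-butyl(but-3-yn-1-yloxy)dimethylsilane | C#CCCO[Si](C)(C)C(C)(C)C | starting material
2 | oxirane | C1CO1 | starting material
3 | (E)-[4-(tert-butyldimethylsilyloxy)-2-methylbut-1-en-1-yl]dimethylalane (formed in situ) | C[Al](C)/C=C(\C)CCO[Si](C)(C)C(C)(C)C | intermediate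
4 | lithium butyl[(E)-4-(tert-butyldimethylsilyloxy)-2-methylbut-1-en-1-yl]dimethylaluminate (formed in situ) | [Li+].CCCC[Al-](C)(C)/C=C(\C)CCO[Si](C)(C)C(C)(C)C | intermediate
5 | (E)-6-(tert-butyldimethylsilyloxy)-4-methylhex-3-en-1-ol | OCC/C=C(\C)CCO[Si](C)(C)C(C)(C)C | intermediate
6 | (E)-(6-bromo-3-methylhex-3-en-1-yloxy)(tert-butyl)dimethylsilane | BrCC/C=C(\C)CCO[Si](C)(C)C(C)(C)C | intermediate
7 | prop-2-yn-1-ol | C#CCO | starting material
8 | (E)-[6-(tert-butyldimethylsilyloxy)-4-methylhex-3-en-1-yl]magnesium bromide (formed in situ) | Br[Mg]CC/C=C(\C)CCO[Si](C)(C)C(C)(C)C | intermediate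
9 | chelated alkenylmagnesium alkoxide, 4-[(E)-6-(tert-butyldimethylsilyloxy)-4-methylhex-3-en-1-yl]-2,5-dihydro-1,2-oxamagnesole (formed in situ) | [Mg]1OCC(CC/C=C(\C)CCO[Si](C)(C)C(C)(C)C)=C1 | intermediate
10 | (Z)-2-[(E)-6-(tert-butyldimethylsilyloxy)-4-methylhex-3-en-1-yl]-3-iodoprop-2-en-1-ol | I/C=C(\CO)CC/C=C(\C)CCO[Si](C)(C)C(C)(C)C | intermediate
11 | 2-(tert-butyldiphenylsilyloxy)acetaldehyde | O=CCO[Si](c1ccccc1)(c1ccccc1)C(C)(C)C | starting material
12 | ethyl 2-(triphenyl-λ5-phosphanylidene)propanoate | CCOC(=O)C(C)=P(c1ccccc1)(c1ccccc1)c1ccccc1 | starting material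
13 | ethyl (E)-4-(tert-butyldiphenylsilyloxy)-2-methylbut-2-enoate | CCOC(=O)/C(C)=C/CO[Si](c1ccccc1)(c1ccccc1)C(C)(C)C | intermediate
14 | (E)-4-(tert-butyldiphenylsilyloxy)-2-methylbut-2-enoic acid | OC(=O)/C(C)=C/CO[Si](c1ccccc1)(c1ccccc1)C(C)(C)C | intermediate
15 | (Z)-2-[(E)-6-(tert-butyldimethylsilyloxy)-4-methylhex-3-en-1-yl]-3-iodoprop-2-en-1-yl (E)-4-(tert-butyldiphenylsilyloxy)-2-methylbut-2-enoate | I/C=C(\COC(=O)/C(C)=C/CO[Si](c1ccccc1)(c1ccccc1)C(C)(C)C)CC/C=C(\C)CCO[Si](C)(C)C(C)(C)C | intermediate
16 | (Z)-2-[(E)-6-hydroxy-4-methylhex-3-en-1-yl]-3-iodoprop-2-en-1-yl (E)-4-(tert-butyldiphenylsilyloxy)-2-methylbut-2-enoate | I/C=C(\COC(=O)/C(C)=C/CO[Si](c1ccccc1)(c1ccccc1)C(C)(C)C)CC/C=C(\C)CCO | intermediate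
17 | (Z)-3-iodo-2-[(E)-4-methyl-6-oxohex-3-en-1-yl]prop-2-en-1-yl (E)-4-(tert-butyldiphenylsilyloxy)-2-methylbut-2-enoate | I/C=C(\COC(=O)/C(C)=C/CO[Si](c1ccccc1)(c1ccccc1)C(C)(C)C)CC/C=C(\C)CC=O | intermediate
18 | buta-2,3-dien-1-ol | C=C=CCO | starting material
19 | 1-[(buta-2,3-dien-1-yloxy)methyl]-4-methoxybenzene | C=C=CCOCc1ccc(OC)cc1 | intermediate
20 | (Z)-2,2'-[4-(4-methoxybenzyloxy)but-2-ene-1,2-diyl]bis(4,4,5,5-tetramethyl-1,3,2-dioxaborolane) | COc1ccc(COC/C=C(\CB2OC(C)(C)C(C)(C)O2)B2OC(C)(C)C(C)(C)O2)cc1 | intermediate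
21 | O8-pinacolboryl borate ester of 22 (formed in situ) | C=C(B1OC(C)(C)C(C)(C)O1)[C@@H](COCc1ccc(OC)cc1)[C@H](OB1OC(C)(C)C(C)(C)O1)C/C(C)=C/CC/C(COC(=O)/C(C)=C/CO[Si](c1ccccc1)(c1ccccc1)C(C)(C)C)=C/I | intermediate
22 | (Z)-2-[(3E,6R,7S)-6-hydroxy-7-(4-methoxybenzyloxymethyl)-4-methyl-8-(4,4,5,5-tetramethyl-1,3,2-dioxaborolan-2-yl)nona-3,8-dien-1-yl]-3-iodoprop-2-en-1-yl (E)-4-(tert-butyldiphenylsilyloxy)-2-methylbut-2-enoate; (7S,8R) in germacrane numbering | C=C(B1OC(C)(C)C(C)(C)O1)[C@@H](COCc1ccc(OC)cc1)[C@H](O)C/C(C)=C/CC/C(COC(=O)/C(C)=C/CO[Si](c1ccccc1)(c1ccccc1)C(C)(C)C)=C/I | intermediate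
23 | 6-O-methanesulfonate of 22, (3E,6R,7S)-nonadienyl chain; (7S,8R) in germacrane numbering | C=C(B1OC(C)(C)C(C)(C)O1)[C@@H](COCc1ccc(OC)cc1)[C@H](OS(C)(=O)=O)C/C(C)=C/CC/C(COC(=O)/C(C)=C/CO[Si](c1ccccc1)(c1ccccc1)C(C)(C)C)=C/I | intermediate
24 | carbon dioxide | O=C=O | starting material
25 | potassium tert-butoxy(pinacolato)alkenylborate of 23 (formed in situ) | C=C([B-]1(OC(C)(C)C)OC(C)(C)C(C)(C)O1)[C@@H](COCc1ccc(OC)cc1)[C@H](OS(C)(=O)=O)C/C(C)=C/CC/C(COC(=O)/C(C)=C/CO[Si](c1ccccc1)(c1ccccc1)C(C)(C)C)=C/I.[K+] | intermediate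
26 | potassium 2-substituted acrylate, boronate of 23 replaced by CO2K (formed in situ) | C=C(C(=O)[O-])[C@@H](COCc1ccc(OC)cc1)[C@H](OS(C)(=O)=O)C/C(C)=C/CC/C(COC(=O)/C(C)=C/CO[Si](c1ccccc1)(c1ccccc1)C(C)(C)C)=C/I.[K+] | intermediate
27 | (Z)-3-iodo-2-{(E)-5-[(2S,3S)-3-(4-methoxybenzyloxymethyl)-4-methylidene-5-oxotetrahydrofuran-2-yl]-4-methylpent-3-en-1-yl}prop-2-en-1-yl (E)-4-(tert-butyldiphenylsilyloxy)-2-methylbut-2-enoate | C=C1C(=O)O[C@@H](C/C(C)=C/CC/C(COC(=O)/C(C)=C/CO[Si](c2ccccc2)(c2ccccc2)C(C)(C)C)=C/I)[C@@H]1COCc1ccc(OC)cc1 | intermediate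
28 | (Z)-2-{(E)-5-[(2S,3S)-3-(hydroxymethyl)-4-methylidene-5-oxotetrahydrofuran-2-yl]-4-methylpent-3-en-1-yl}-3-iodoprop-2-en-1-yl (E)-4-(tert-butyldiphenylsilyloxy)-2-methylbut-2-enoate | C=C1C(=O)O[C@@H](C/C(C)=C/CC/C(COC(=O)/C(C)=C/CO[Si](c2ccccc2)(c2ccccc2)C(C)(C)C)=C/I)[C@@H]1CO | intermediate
29 | (Z)-2-{(E)-5-[(2S,3R)-3-formyl-4-methylidene-5-oxotetrahydrofuran-2-yl]-4-methylpent-3-en-1-yl}-3-iodoprop-2-en-1-yl (E)-4-(tert-butyldiphenylsilyloxy)-2-methylbut-2-enoate | C=C1C(=O)O[C@@H](C/C(C)=C/CC/C(COC(=O)/C(C)=C/CO[Si](c2ccccc2)(c2ccccc2)C(C)(C)C)=C/I)[C@@H]1C=O | intermediate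
30 | [(3aS,4R,5Z,9E,11aS)-4-hydroxy-10-methyl-3-methylidene-2-oxo-2,3,3a,4,7,8,11,11a-octahydrocyclodeca[b]furan-6-yl]methyl (E)-4-(tert-butyldiphenylsilyloxy)-2-methylbut-2-enoate | C=C1C(=O)O[C@H]2C/C(C)=C/CC/C(COC(=O)/C(C)=C/CO[Si](c3ccccc3)(c3ccccc3)C(C)(C)C)=C/[C@@H](O)[C@H]12 | intermediate
31 | CNP0326626.1, [(3aS,4R,5Z,9E,11aS)-4-hydroxy-10-methyl-3-methylidene-2-oxo-2,3,3a,4,7,8,11,11a-octahydrocyclodeca[b]furan-6-yl]methyl (E)-4-hydroxy-2-methylbut-2-enoate | C=C1C(=O)O[C@H]2C/C(C)=C/CC/C(COC(=O)/C(C)=C/CO)=C/[C@@H](O)[C@H]12 | target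

Total step count: 17. Longest linear sequence: 13 steps (steps 1, 2, 3, 6, 7, 8, 11, 12, 13, 14, 15, 16, 17; from 1 to 31).

Steps most likely to fail

Step 13. Transmetalation of the hindered pinacol boronate may be slow, so that free alkoxide or the carboxylate acts as a base and the mesylate is lost by E2 towards C9 before carboxylation and ring closure can mesh. The fallback sets out from alcohol 22 and activates C8 only after the C–C bond is made. Compound 22 is carboxylated without mesylation (t-BuOK 2.1 equiv, (IPr)CuCl, CO2, THF) and the salt is neutralised cold (pH 5 buffer, 0 °C) to the γ-hydroxy acrylic acid F1. F1 is used at once in a Mitsunobu lactonisation (PPh3, DIAD, toluene, −20 °C), in which the oxyphosphonium at C8 is displaced by the carboxylate with inversion. The fallback comes back to the route at lactone 27.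

Step 11. Allylboration with the hindered (Z)-2-boryl allylboronate may be slow, which would allow the β,γ-unsaturated aldehyde to isomerise into conjugation and would erode enantio- and diastereocontrol. The fallback sets out from aldehyde 17 and allene 19 and generates the nucleophile catalytically instead of using the preformed reagent 20. A copper-catalysed three-component borylative allylation (CuCl, chiral bisphosphine, NaOt-Bu (cat.), B2pin2, THF, 4 °C) proceeds through a (Z)-2-boryl allylcopper species and the same chair-like addition, giving borate 21 in situ. Work-up returns the route at alcohol 22; no new compound is involved.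

Step 16. Addition to the aldehyde may show poor facial selectivity at C6, and the sensitive aldehyde may isomerise during the slow addition. The fallback sets out from aldehyde 29 and replaces substrate control in the C–C bond formation by reagent control in a carbonyl reduction. The cyclisation is run as in step 16, and the alcohol mixture containing the C6 epimer F2 is oxidised (Dess–Martin periodinane, NaHCO3, CH2Cl2, 0 °C) to the macrocyclic enone F3. F3 is reduced 1,2 with a CBS oxazaborolidine and catecholborane at −78 °C, with the catalyst enantiomer chosen for the (6R) alcohol. The fallback comes back to the route at 30.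

Further compounds
F1 | step 13 | γ-hydroxy acrylic acid, (7S,8R) in germacrane numbering, boronate of 22 replaced by CO2H | C=C(C(=O)O)[C@@H](COCc1ccc(OC)cc1)[C@H](O)C/C(C)=C/CC/C(COC(=O)/C(C)=C/CO[Si](c1ccccc1)(c1ccccc1)C(C)(C)C)=C/I
F0 | step 11 | none | none
F2 | step 16 | C6 epimer of 30, (3aS,4S,5Z,9E,11aS) | C=C1C(=O)O[C@H]2C/C(C)=C/CC/C(COC(=O)/C(C)=C/CO[Si](c3ccccc3)(c3ccccc3)C(C)(C)C)=C/[C@H](O)[C@H]12
F3 | step 16 | macrocyclic C6 enone, (3aR,5Z,9E,11aS)-4-oxo analogue of 30 | C=C1C(=O)O[C@H]2C/C(C)=C/CC/C(COC(=O)/C(C)=C/CO[Si](c3ccccc3)(c3ccccc3)C(C)(C)C)=C/C(=O)[C@H]12
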